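**Retrosynthetic overview**
1. 6 ⇐ 5: the target is the protonated form of its trisodium salt, reached by cation exchange.
2. 5 ⇐ 3 (key step): disconnect the C3–O and C3'–O bonds. Both sulfate esters go back to C–H bonds and arrive as complete C–O–SO3 units from peroxodisulfate. The free 4'-OH steers both attacks, so it never has to be distinguished from a 3'-OH.
3. 3 ⇐ 1: O–S disconnection at the 7-OH, the most acidic phenol of apigenin.
4. Ring order: no ring is built. Rings A, C and B are bought intact in apigenin 1.

Assumption: the target has no stereocentre and no stable chiral axis, so no stereocontrol is needed; because it is drawn as the free tris(hydrogen sulfate), the sodium salt is converted into that form in the last step.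

**Step 1**
Reactants: 1 apigenin
Product: 3 sodium apigenin 7-sulfate, via pyridinium apigenin 7-sulfate 2 (not isolated)
Conditions: SO3·pyridine (1.15 equiv), pyridine, 0 °C to rt, 14 h; aq NaHCO3 to pH 7; gel filtration on hydroxypropylated dextran (H2O to MeOH), recovered 1 recycled
Reagents that add atoms: sulfur trioxide–pyridine complex, [O-]S(=O)(=O)[n+]1ccccc1; sodium hydrogen carbonate NaHCO3, [Na+].OC(=O)[O-]
Why: O-sulfation with a sulfur trioxide–amine complex, in which limiting reagent takes the 7-OH (the most acidic, unhindered phenol, conjugated to C4=O through ring A) ahead of the 4'-OH, while the 5-OH is locked in its hydrogen bond to C4=O and mono- and disulfate separate cleanly by charge.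

**Step 2**
Reactants: 3 sodium apigenin 7-sulfate
Product: 5 trisodium quercetin 3,3',7-trissulfate, via disodium kaempferol 3,7-disulfate 4 (not isolated)
Conditions: Na2S2O8 (2.4 equiv, four portions over 24 h), Na2CO3/NaHCO3 buffer (pH 9.7), 1 M Na2SO4, Na2H2EDTA (1 mol%), degassed H2O, N2, dark, 30 °C, 48 h; MeOH to throw out Na2SO4; anion exchange, then gel filtration
Reagents that add atoms: sodium peroxodisulfate Na2S2O8, [Na+].[Na+].[O-]S(=O)(=O)OOS(=O)(=O)[O-]
Why: Proposed new method: at pH 9.7 only the 4'-OH is ionised (the chelated 5-OH stays protonated and ring A is deactivated by the 7-sulfate), and the charge of this phenolate is relayed to C3 (the vinylogous para carbon, alpha to C4=O) and to the equivalent ortho carbons C3'/C5', so carbon displaces sulfate from the O–O bond of the peroxodisulfate first at the remote, less charge-repelled C3 (loss of the acidic C3 proton restores the flavone as 4) and then, with C3 and C1' blocked and ring B twisted out of conjugation by the 3-sulfate, at an ortho carbon to place the C3'–OSO3 ester beside a still free 4'-OH, the encounter of like charges being sped up by the high ionic strength; the closest known reaction type is the Elbs persulfate oxidation of phenolates (para, or ortho when para is blocked) and of 4-pyridone anions at the carbon alpha to the carbonyl, which has not been shown on a flavone C3–H bond or on a sulfated flavonol.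

**Step 3**
Reactants: 5 trisodium quercetin 3,3',7-trissulfate
Product: 6 quercetin 3,3',7-trissulfate
Conditions: sulfonated polystyrene cation-exchange resin (H+ form), H2O, 0–4 °C, short column, about 5 min contact; eluate frozen at once and freeze-dried
Reagents that add atoms: none
Why: Cation exchange on a sulfonic acid resin swaps the three sodium ions for protons without touching a covalent bond, and short cold contact with immediate freeze-drying keeps the acid-labile aryl and enol sulfate esters from autocatalytic hydrolysis.

**Compound list**
1 | apigenin, 5,7-dihydroxy-2-(4-hydroxyphenyl)-4H-chromen-4-one (achiral) | O=c1cc(-c2ccc(O)cc2)oc2cc(O)cc(O)c12 | starting material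
2 | pyridinium apigenin 7-sulfate, pyridinium salt of the 7-O-sulfate ester with 5-OH and 4'-OH free (achiral) | O=c1cc(-c2ccc(O)cc2)oc2cc(OS(=O)(=O)[O-])cc(O)c12.c1cc[nH+]cc1 | intermediate
3 | sodium apigenin 7-sulfate (achiral) | O=c1cc(-c2ccc(O)cc2)oc2cc(OS(=O)(=O)[O-])cc(O)c12.[Na+] | intermediate
4 | disodium kaempferol 3,7-disulfate, flavonol with sulfate esters on O3 and O7 and with 5-OH and 4'-OH free (achiral) | O=c1c(OS(=O)(=O)[O-])c(-c2ccc(O)cc2)oc2cc(OS(=O)(=O)[O-])cc(O)c12.[Na+].[Na+] | intermediate
5 | trisodium quercetin 3,3',7-trissulfate, sulfate esters on O3, O3' and O7 with 5-OH and 4'-OH free (achiral) | O=c1c(OS(=O)(=O)[O-])c(-c2ccc(O)c(OS(=O)(=O)[O-])c2)oc2cc(OS(=O)(=O)[O-])cc(O)c12.[Na+].[Na+].[Na+] | intermediate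
6 | quercetin 3,3',7-trissulfate, free tris(hydrogen sulfate) (achiral) | O=c1c(OS(=O)(=O)O)c(-c2ccc(O)c(OS(=O)(=O)O)c2)oc2cc(OS(=O)(=O)O)cc(O)c12 | target

**Total step count:** 3. **Longest linear sequence:** 3.

**Three steps most likely to fail**

**Step 2 (the proposed new step).**
- C3 may be too weak a nucleophile, because its charge is shared with the C4 carbonyl oxygen.
- Ortho attack is the slow, low-yielding mode of persulfate oxidation.
- A third equivalent can attack C5'. This is slowed because the 4'-OH of 5 is hydrogen-bonded to the neighbouring sulfate and is less ionised at pH 9.7.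
- Upward pH drift would ionise the 5-OH and open ring A at C8.
- Whichever of the two positions reacts first, the second equivalent converges on 5. Under-oxidised material is recovered by charge and resubmitted.

The fallback uses known chemistry, sets out from 1 and comes back at 4. The C3–O bond is made by the classical flavone-to-flavonol sequence. Exhaustive benzylation of 1 (BnBr, K2CO3, DMF, 80 °C) gives 5,7,4'-tri-O-benzylapigenin F1. Deprotonation at C3 with LiN(iPr)2 (THF, −78 °C), trapping with B(OMe)3 and oxidation with H2O2/AcOH gives 5,7,4'-tri-O-benzylkaempferol F2. Its single free hydroxyl is sulfated (SO3·pyridine, DMF, then NaHCO3) to sodium 5,7,4'-tri-O-benzylkaempferol 3-sulfate F3. Hydrogenolysis (H2, Pd/C, MeOH/THF) gives sodium kaempferol 3-sulfate F4. Limiting SO3·pyridine then takes the 7-OH as in step 1 and, after NaHCO3, delivers 4, now isolated. From there only one equivalent of Na2S2O8 is needed, in the ordinary ortho mode of the Elbs oxidation of a para-blocked phenol, to reach 5.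

**Step 1.** The gap in reactivity between 7-OH and 4'-OH is modest, so the 4'-sulfate and the 4',7-disulfate can contaminate 3, and isomeric monosulfate salts are hard to separate.

The fallback sets out from 1 and comes back at 3. It uses a masked, neutral sulfate that can be chromatographed. Treating 1 with 2,2,2-trichloroethyl chlorosulfate (1.0 equiv, K2CO3, acetone/DMF, 0 °C) gives apigenin 7-(2,2,2-trichloroethyl sulfate) F5, which is freed from its 4'-isomer and the bis-diester on silica gel. Reductive unmasking (Zn, HCO2NH4, MeOH, rt) gives ammonium apigenin 7-sulfate F6. Evaporation from aqueous NaHCO3 then gives 3.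

**Step 3.** The free acid can hydrolyse itself on the strongly acidic beads or while it concentrates during drying, with the 3-sulfate most at risk.

The fallback sets out from 5 and comes back at 6. It uses precipitation-driven metathesis in place of an acidic resin. BaCl2 in H2O/EtOH converts 5 into the precipitated salt tribarium bis(quercetin 3,3',7-trissulfate) F7. This is resuspended in ice water and titrated with exactly three equivalents of H2SO4 per formula unit. BaSO4 is spun off, and the supernatant is a salt-free solution of 6 that never sees excess acid. It is frozen and dried, or used as it is.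

**Further compounds**
F1 | step 2 | 5,7,4'-tri-O-benzylapigenin | O=c1cc(-c2ccc(OCc3ccccc3)cc2)oc2cc(OCc3ccccc3)cc(OCc3ccccc3)c12
F2 | step 2 | 5,7,4'-tri-O-benzylkaempferol | O=c1c(O)c(-c2ccc(OCc3ccccc3)cc2)oc2cc(OCc3ccccc3)cc(OCc3ccccc3)c12
F3 | step 2 | sodium 5,7,4'-tri-O-benzylkaempferol 3-sulfate | O=c1c(OS(=O)(=O)[O-])c(-c2ccc(OCc3ccccc3)cc2)oc2cc(OCc3ccccc3)cc(OCc3ccccc3)c12.[Na+]
F4 | step 2 | sodium kaempferol 3-sulfate | O=c1c(OS(=O)(=O)[O-])c(-c2ccc(O)cc2)oc2cc(O)cc(O)c12.[Na+]
F5 | step 1 | apigenin 7-(2,2,2-trichloroethyl sulfate) | O=c1cc(-c2ccc(O)cc2)oc2cc(OS(=O)(=O)OCC(Cl)(Cl)Cl)cc(O)c12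
F6 | step 1 | ammonium apigenin 7-sulfate | O=c1cc(-c2ccc(O)cc2)oc2cc(OS(=O)(=O)[O-])cc(O)c12.[NH4+]
F7 | step 3 | tribarium bis(quercetin 3,3',7-trissulfate) | [Ba+2].[Ba+2].[Ba+2].O=c1c(OS(=O)(=O)[O-])c(-c2ccc(O)c(OS(=O)(=O)[O-])c2)oc2cc(OS(=O)(=O)[O-])cc(O)c12.O=c1c(OS(=O)(=O)[O-])c(-c2ccc(O)c(OS(=O)(=O)[O-])c2)oc2cc(OS(=O)(=O)[O-])cc(O)c12
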